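**Strategy.** Ring A (O1, C2=O, C3–CH3, C4H, C5) with its exocyclic C5=C6 bond is read as an enol ester. O1–C5=C6 is the enol of an aldehyde, and C2–C4 is a methacrylate metallated at C4. Everything rests on joining the two sp2 carbons C4 and C5 late, by a 5-exo intramolecular Heck reaction of 21, the (E)-enol ester of (Z)-3-iodo-2-methylacrylic acid. One operation closes ring A and sets the Z alkene stereospecifically. The spiro core is made without protecting groups from nepetalactone. Its cis-fused lactone is a temporary ring that directs hydrogenation (C7) and alkylation (spiro C12) before an aldol condensation closes ring C.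

Key step: step 13

Atom labels (target):
- Ring A: O1, C2(=O), C3(CH3), C4H, C5.
- Chain: C6H=, C7H(CH3).
- Ring B (cyclopentane): C8 (bears C7), C9, C10, C11 (bears CH3), spiro C12.
- Ring C (cyclohexene): C12, C13H2, C14H=, C15(CH3)=, C16H(O-acyl), C17H2.
- The target is 5Z,7S,8R,11S,12S,16S.
- In the bicyclic intermediates the lactone carbonyl carbon is the future C13 and the OCH2 carbon is the future C6.

Assumption: (4aS,7S,7aR)-nepetalactone (main constituent of catnip oil, otherwise three known steps from (S)-citronellal) and 2-(bromomethyl)but-1-ene are taken as catalogue compounds.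

Step 1
Reactants: 1 (4aS,7S,7aR)-nepetalactone
Product: 2 (4S,4aR,7S,7aR)-dihydronepetalactone
Conditions: H2 (1 atm), Pd/C, EtOAc, rt
Reagents that add atoms: none
Why: Heterogeneous syn-hydrogenation of the trisubstituted enol-lactone alkene should occur on the convex face of the cis-fused bicycle (the face of H8 and H12), which sets C7 as S.

Step 2
Reactants: 2 (4S,4aR,7S,7aR)-dihydronepetalactone; 3 2-(bromomethyl)but-1-ene
Product: 5 (4S,4aR,7S,7aR)-4,7-dimethyl-7a-(2-methylidenebutyl)hexahydrocyclopenta[c]pyran-1(3H)-one, via lithium enolate 4 (not isolated)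
Conditions: LiN(i-Pr)2, THF, −78 °C; then 3, DMPU, −78 → 0 °C
Reagents that add atoms: none
Why: Alkylation of a ring-fusion lactone enolate with a reactive allylic bromide should take place on the convex face so that the cis fusion is kept, which sets quaternary C12 with the new C17 arm cis to the C11 methyl group and the lactone carbonyl (future C13) cis to the C8 side chain.

Step 3
Reactants: 5 alkylated lactone
Product: 6 (4S,4aR,7S,7aR)-4,7-dimethyl-7a-(2-methylidenebutyl)octahydrocyclopenta[c]pyran-1-ol (lactol, both epimers at the acetal carbon)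
Conditions: i-Bu2AlH, CH2Cl2, −78 °C; aq. potassium sodium tartrate
Reagents that add atoms: none
Why: Partial reduction of a hindered lactone with i-Bu2AlH should stop at the aluminium acetal at low temperature, the isolated alkene is inert, and no stereocentre of the target is touched.

Step 4
Reactants: 6 lactol
Product: 8 2-{(1R,2R,5S)-2-[(2S)-1-hydroxypropan-2-yl]-5-methyl-1-(2-methylidenebutyl)cyclopentyl}acetaldehyde, via methyl enol ether 7 (not isolated)
Conditions: MeOCH2PPh3Cl, KOt-Bu, THF, 0 °C → rt; then 2 M HCl, THF, rt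
Reagents that add atoms: (methoxymethyl)triphenylphosphonium chloride, COC[P+](c1ccccc1)(c1ccccc1)c1ccccc1.[Cl-]; water, O
Why: Wittig methoxymethylenation of the open hydroxy-aldehyde form of the lactol followed by enol-ether hydrolysis is a one-carbon homologation that turns the former lactone carbon into the C13 methylene group, adds C14 and opens the temporary ring without touching a stereocentre.

Step 5
Reactants: 8 homologated aldehyde
Product: 10 2-{(1S,2R,5S)-2-[(2S)-1-hydroxypropan-2-yl]-5-methyl-1-(2-oxobutyl)cyclopentyl}acetaldehyde, via secondary ozonide 9 (not isolated)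
Conditions: O3, CH2Cl2, −78 °C; then Me2S, −78 °C → rt
Reagents that add atoms: ozone, [O-][O+]=O
Why: Ozonolysis with reductive work-up cleaves the only C=C bond of 8 and unmasks the C16 ethyl ketone, while the aldehyde and the free alcohol survive brief exposure at −78 °C.

Step 6
Reactants: 10 keto aldehyde
Product: 12 (1R,4S,5S)-1-[(2S)-1-hydroxypropan-2-yl]-4,8-dimethylspiro[4.5]dec-8-en-7-one, via aldol adduct 11 (not isolated)
Conditions: KOH, MeOH, rt → 50 °C
Reagents that add atoms: none
Why: Intramolecular aldol condensation (6-enolendo-exo-trig) of the 1,5-keto aldehyde joins C15 to C14 and closes ring C as the 2-methylcyclohexenone, this being the only feasible closure because every other enolate–carbonyl pairing would give a four-membered ring.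

Step 7
Reactants: 12 enone alcohol
Product: 13 (2S)-2-[(1R,4S,5S)-4,8-dimethyl-7-oxospiro[4.5]dec-8-en-1-yl]propanal
Conditions: Dess–Martin periodinane, CH2Cl2, 0 °C → rt
Reagents that add atoms: none
Why: Dess–Martin oxidation converts the primary alcohol into the C6 aldehyde under near-neutral conditions, so the α-stereocentre C7 and the enone should be unaffected.

Step 8
Reactants: 13 enone aldehyde
Product: 14 (1R,4S,5S)-4,8-dimethyl-1-[(2R,3E)-4-(4,4,5,5-tetramethyl-1,3,2-dioxaborolan-2-yl)but-3-en-2-yl]spiro[4.5]dec-8-en-7-one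
Conditions: Cl2CHBpin, CrCl2, LiI, THF, rt
Reagents that add atoms: 2-(dichloromethyl)-4,4,5,5-tetramethyl-1,3,2-dioxaborolane, CC1(C)OB(C(Cl)Cl)OC1(C)C
Why: The Takai–Utimoto olefination with the geminal dichromium reagent adds C5, is aldehyde-selective (the ketone is left), non-basic (C7 keeps its geometry, its descriptor changing only through priorities) and E-selective.

Step 9
Reactants: 14 (E)-alkenyl pinacol boronate
Product: 15 potassium trifluoro{(1E,3R)-3-[(1R,4S,5S)-4,8-dimethyl-7-oxospiro[4.5]dec-8-en-1-yl]but-1-en-1-yl}borate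
Conditions: KHF2, MeOH/H2O, rt
Reagents that add atoms: potassium hydrogen difluoride, [K+].[F-].F
Why: Ligand exchange at boron with KHF2 gives the trifluoroborate needed for the C–O coupling with retention of the E geometry.

Step 10
Reactants: 16 propargyl alcohol
Product: 18 (Z)-3-iodo-2-methylprop-2-en-1-ol, via cyclic alkenylmagnesium alkoxide 17 (not isolated)
Conditions: MeMgBr, CuI (cat.), Et2O, −10 °C → rt; then I2, 0 °C
Reagents that add atoms: methylmagnesium bromide, C[Mg]Br; iodine, II
Why: Copper-catalysed anti-carbomagnesiation of the propargylic alkoxide places methyl on the inner carbon and magnesium in a five-membered chelate, so iodinolysis with retention gives iodine cis to CH2OH.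

Step 11
Reactants: 18 (Z)-3-iodo-2-methylprop-2-en-1-ol
Product: 20 (Z)-3-iodo-2-methylprop-2-enoic acid, via (Z)-3-iodo-2-methylprop-2-enal 19 (not isolated)
Conditions: TEMPO (cat.), PhI(OAc)2, MeCN/H2O, rt
Reagents that add atoms: water, O
Why: Oxoammonium (TEMPO) oxidation in aqueous medium carries the allylic alcohol through the hydrated aldehyde to the acid quickly enough that the Z iodoalkene should not isomerise.

Step 12
Reactants: 15 potassium (E)-alkenyltrifluoroborate; 20 (Z)-3-iodo-2-methylprop-2-enoic acid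
Product: 21 (1E,3S)-3-[(1R,4S,5S)-4,8-dimethyl-7-oxospiro[4.5]dec-8-en-1-yl]but-1-en-1-yl (2Z)-3-iodo-2-methylprop-2-enoate
Conditions: CuBr (cat.), DMAP, O2 (1 atm), 4 Å molecular sieves, MeCN, 40–60 °C (20 in excess)
Reagents that add atoms: none
Why: The aerobic copper-catalysed Chan–Lam–Evans-type coupling of an alkenyltrifluoroborate with a carboxylic acid forms O1–C5 with retention of alkene geometry, so the E enol ester required by step 13 is obtained while the C4–I bond is not engaged.

Step 13
Reactants: 21 (E)-enol ester of the (Z)-iodoacrylic acid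
Product: 22 (5Z)-5-{(2S)-2-[(1R,4S,5S)-4,8-dimethyl-7-oxospiro[4.5]dec-8-en-1-yl]propylidene}-3-methylfuran-2(5H)-one
Conditions: Pd(OAc)2 (cat.), PPh3, Ag2CO3, MeCN, 60 °C
Reagents that add atoms: none
Why: Zerovalent palladium inserts into the C4–I bond with retention, Ag2CO3 strips iodide, and the cationic alkenylpalladium adds syn across the tethered enol-ester alkene so that C4 bonds to C5 and palladium sits on C6; rotation about C5–C6 and syn β-hydride elimination of H5 then release the dienolide. The reaction type is the intramolecular Mizoroki–Heck reaction, the closest known cases being the 5-exo closures of N-alkenyl 2-halobenzamides to 3-alkylideneisoindolinones and the internal (α) Heck vinylation of vinyl esters and enol ethers under cationic conditions. Ring A closes in the 5-exo-trig mode, C6 staying outside the ring. No stereocentre is formed; the syn-addition/syn-elimination sequence converts the E enol ester into the Z C5=C6 alkene (O1 cis to C7), which is also the more stable isomer. The step needs 5-exo rather than 6-endo insertion, secured by the three-atom tether and by the polarisation of the enol ester that sends the carbon ligand to the oxygen-bearing C5. It also needs loss of H5 rather than H7, secured because H5 is allylic, α to oxygen and leads to the conjugated dienolide while H7 sits on a crowded tertiary carbon, and silver removes the palladium hydride before it can re-add, so C7 and the enone of ring C are left alone.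

Step 14
Reactants: 22 butenolide enone
Product: 23 (5Z)-5-{(2S)-2-[(1R,4S,5S,7R)-7-hydroxy-4,8-dimethylspiro[4.5]dec-8-en-1-yl]propylidene}-3-methylfuran-2(5H)-one (16R alcohol)
Conditions: NaBH4, CeCl3·7H2O, MeOH, −78 °C
Reagents that add atoms: none
Why: In the Luche reduction the CeCl3-activated enone should react 1,2 and faster than the vinylogous enol lactone of ring A, and hydride should add to the C16 face syn to C8 because the C11 methyl group lies over the other face, which sets 16R (OH cis to C11), the epimer required for the inversion in step 15.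

Step 15
Reactants: 23 16R allylic alcohol; 24 3-phenylpropanoic acid
Product: 25 (1R,4S,5S,7S)-4,8-dimethyl-1-{(2S)-1-[(2Z)-4-methyl-5-oxofuran-2(5H)-ylidene]propan-2-yl}spiro[4.5]dec-8-en-7-yl 3-phenylpropanoate (target)
Conditions: PPh3, DIAD, toluene, 0 °C → rt
Reagents that add atoms: none
Why: In the Mitsunobu esterification the carboxylate displaces the activated alcohol by SN2 from the open face syn to C8, which inverts C16 to S and installs the ester in the same operation.

**Compound list**

1 | (4aS,7S,7aR)-nepetalactone (4,7-dimethyl-5,6,7,7a-tetrahydrocyclopenta[c]pyran-1(4aH)-one) | O=C1OC=C(C)[C@H]2CC[C@H](C)[C@@H]12 | starting material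
2 | (4S,4aR,7S,7aR)-dihydronepetalactone (H4, H4a and H7a all cis) | O=C1OC[C@@H](C)[C@H]2CC[C@H](C)[C@@H]12 | intermediate
3 | 2-(bromomethyl)but-1-ene | C=C(CC)CBr | starting material
4 | lithium enolate of 2 (C12=C13 enolate; C7, C8, C11 as in 2) | [Li+].[O-]C1OC[C@@H](C)[C@H]2CC[C@H](C)C=12 | intermediate
5 | (4S,4aR,7S,7aR)-4,7-dimethyl-7a-(2-methylidenebutyl)hexahydrocyclopenta[c]pyran-1(3H)-one | O=C1OC[C@@H](C)[C@H]2CC[C@H](C)[C@@]12CC(=C)CC | intermediate
6 | (4S,4aR,7S,7aR)-4,7-dimethyl-7a-(2-methylidenebutyl)octahydrocyclopenta[c]pyran-1-ol (both acetal epimers) | OC1OC[C@@H](C)[C@H]2CC[C@H](C)[C@@]12CC(=C)CC | intermediate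
7 | methyl enol ether of 8 (2-methoxyethenyl in place of CH2CHO, E/Z mixture; stereocentres placed as in 8) | OC[C@@H](C)[C@H]1CC[C@H](C)[C@]1(C=COC)CC(=C)CC | intermediate
8 | 2-{(1R,2R,5S)-2-[(2S)-1-hydroxypropan-2-yl]-5-methyl-1-(2-methylidenebutyl)cyclopentyl}acetaldehyde | OC[C@@H](C)[C@H]1CC[C@H](C)[C@]1(CC=O)CC(=C)CC | intermediate
9 | secondary ozonide (3-ethyl-1,2,4-trioxolan-3-yl)methyl analogue of 8 | OC[C@@H](C)[C@H]1CC[C@H](C)[C@]1(CC=O)CC1(CC)OCOO1 | intermediate
10 | 2-{(1S,2R,5S)-2-[(2S)-1-hydroxypropan-2-yl]-5-methyl-1-(2-oxobutyl)cyclopentyl}acetaldehyde | OC[C@@H](C)[C@H]1CC[C@H](C)[C@]1(CC=O)CC(=O)CC | intermediate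
11 | aldol adduct, 9-hydroxy-8-methyl-7-ketone of the spiro[4.5]decane (C14, C15 epimers; other centres as in 12) | OC[C@@H](C)[C@H]1CC[C@H](C)[C@@]12CC(O)C(C)C(=O)C2 | intermediate
12 | (1R,4S,5S)-1-[(2S)-1-hydroxypropan-2-yl]-4,8-dimethylspiro[4.5]dec-8-en-7-one | OC[C@@H](C)[C@H]1CC[C@H](C)[C@@]12CC=C(C)C(=O)C2 | intermediate
13 | (2S)-2-[(1R,4S,5S)-4,8-dimethyl-7-oxospiro[4.5]dec-8-en-1-yl]propanal | O=C[C@@H](C)[C@H]1CC[C@H](C)[C@@]12CC=C(C)C(=O)C2 | intermediate
14 | (1R,4S,5S)-4,8-dimethyl-1-[(2R,3E)-4-(4,4,5,5-tetramethyl-1,3,2-dioxaborolan-2-yl)but-3-en-2-yl]spiro[4.5]dec-8-en-7-one | CC1(C)OB(/C=C/[C@@H](C)[C@H]2CC[C@H](C)[C@@]23CC=C(C)C(=O)C3)OC1(C)C | intermediate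
15 | potassium trifluoro{(1E,3R)-3-[(1R,4S,5S)-4,8-dimethyl-7-oxospiro[4.5]dec-8-en-1-yl]but-1-en-1-yl}borate | [K+].F[B-](F)(F)/C=C/[C@@H](C)[C@H]1CC[C@H](C)[C@@]12CC=C(C)C(=O)C2 | intermediate
16 | propargyl alcohol | C#CCO | starting material
17 | cyclic alkenylmagnesium alkoxide (4-methyl-2,5-dihydro-1,2-oxamagnesole) | CC1=C[Mg]OC1 | intermediate
18 | (Z)-3-iodo-2-methylprop-2-en-1-ol | OC/C(C)=C\I | intermediate
19 | (Z)-3-iodo-2-methylprop-2-enal | O=C/C(C)=C\I | intermediate
20 | (Z)-3-iodo-2-methylprop-2-enoic acid | OC(=O)/C(C)=C\I | intermediate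
21 | (1E,3S)-3-[(1R,4S,5S)-4,8-dimethyl-7-oxospiro[4.5]dec-8-en-1-yl]but-1-en-1-yl (2Z)-3-iodo-2-methylprop-2-enoate | I/C=C(/C)C(=O)O/C=C/[C@@H](C)[C@H]1CC[C@H](C)[C@@]12CC=C(C)C(=O)C2 | intermediate
22 | (5Z)-5-{(2S)-2-[(1R,4S,5S)-4,8-dimethyl-7-oxospiro[4.5]dec-8-en-1-yl]propylidene}-3-methylfuran-2(5H)-one | CC1=C/C(=C/[C@@H](C)[C@H]2CC[C@H](C)[C@@]23CC=C(C)C(=O)C3)OC1=O | intermediate
23 | (5Z)-5-{(2S)-2-[(1R,4S,5S,7R)-7-hydroxy-4,8-dimethylspiro[4.5]dec-8-en-1-yl]propylidene}-3-methylfuran-2(5H)-one | CC1=C/C(=C/[C@@H](C)[C@H]2CC[C@H](C)[C@@]23CC=C(C)[C@H](O)C3)OC1=O | intermediate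
24 | 3-phenylpropanoic acid | OC(=O)CCc1ccccc1 | starting material
25 | (1R,4S,5S,7S)-4,8-dimethyl-1-{(2S)-1-[(2Z)-4-methyl-5-oxofuran-2(5H)-ylidene]propan-2-yl}spiro[4.5]dec-8-en-7-yl 3-phenylpropanoate | CC1=C/C(=C/[C@@H](C)[C@H]2CC[C@H](C)[C@@]23CC=C(C)[C@@H](OC(=O)CCc2ccccc2)C3)OC1=O | target

**Total steps:** 15. **Longest linear sequence:** 13 (steps 1–9 and 12–15, from 1).

**Steps most likely to fail**

**Step 13 (Heck ring closure).**
What may go wrong:
- After insertion the alkylpalladium may lose H7 instead of H5. This would move the alkene and erase C7.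
- It may expel the carboxylate by β-acyloxy elimination, which reopens ring A.
- Insertion may occur 6-endo.

Fallback, setting out from 13 and 20 and coming back at 22: C4–C5 is still made in a ring closure, but through a temporary six-membered lactone tethered at the oxygen on C6. Aldehyde-selective Nozaki–Hiyama–Kishi vinylation of 13 (vinyl bromide, CrCl2, cat. NiCl2, DMF) gives the allylic alcohol F1. Steglich esterification with 20 gives the iodoacrylate F2. Lemieux–Johnson cleavage (cat. OsO4, NaIO4) of the only electron-rich alkene gives the α-acyloxy aldehyde F3. An intramolecular Nozaki–Hiyama–Kishi reaction (CrCl2, cat. NiCl2, DMF, high dilution) joins C4 to C5 and gives the 5-hydroxy-5,6-dihydropyran-2-one F4. DBU moves the acyl group to the C5 oxygen and gives the butenolide carbinol F5. MsCl/Et3N gives the mesylate F6, which undergoes E1cB elimination through the furanolate to 22 as the thermodynamically preferred Z isomer.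

**Step 12 (copper-catalysed enol esterification).**
What may go wrong:
- Protodeboronation or oxidative homocoupling of the alkenylborate may outrun C–O bond formation.
- The copper/DMAP system may substitute the iodoacrylate at C4.

Fallback, setting out from 13 and coming back at 22: Seyferth–Gilbert homologation with the Ohira–Bestmann reagent (K2CO3, MeOH) gives the terminal alkyne F7. Ruthenium-catalysed anti-Markovnikov hydroacyloxylation with 20 ([RuCl2(p-cymene)]2, P(4-ClC6H4)3, DMAP, toluene) gives the (Z)-enol ester F8. The Heck closure under the conditions of step 13 then gives, by the same syn/syn course, the (E)-alkylidene butenolide F9. Catalytic I2 in daylight equilibrates F9 to 22.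

**Step 14 (substrate-controlled reduction).**
What may go wrong:
- Facial selectivity at C16 may be poor or reversed, because either ring B carbon can sit axial on ring C.
- Hydride may attack ring A.

Fallback, setting out from 22 and coming back at 25: reagent-controlled Corey–Bakshi–Shibata reduction ((R)-2-methyl-CBS-oxazaborolidine, catecholborane, toluene, −78 °C) gives the (16S)-alcohol F10. F10 is esterified with retention (24, EDC·HCl, DMAP, CH2Cl2) to give 25.

**Further compounds**

F1 | step 13 | allylic alcohol, 1-[(2S)-3-hydroxypent-4-en-2-yl] analogue of 12 (C6 epimers) | C=CC(O)[C@@H](C)[C@H]1CC[C@H](C)[C@@]12CC=C(C)C(=O)C2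
F2 | step 13 | (2Z)-3-iodo-2-methylprop-2-enoate of F1 | C=CC(OC(=O)/C(C)=C\I)[C@@H](C)[C@H]1CC[C@H](C)[C@@]12CC=C(C)C(=O)C2
F3 | step 13 | α-acyloxy aldehyde from cleavage of the vinyl group of F2 | O=CC(OC(=O)/C(C)=C\I)[C@@H](C)[C@H]1CC[C@H](C)[C@@]12CC=C(C)C(=O)C2
F4 | step 13 | 5-hydroxy-3-methyl-6-substituted 5,6-dihydropyran-2-one (C5, C6 epimers) | CC1=CC(O)C(OC1=O)[C@@H](C)[C@H]1CC[C@H](C)[C@@]12CC=C(C)C(=O)C2
F5 | step 13 | 5-(1-hydroxyalkyl)-3-methylfuran-2(5H)-one (butenolide carbinol) | CC1=CC(OC1=O)C(O)[C@@H](C)[C@H]1CC[C@H](C)[C@@]12CC=C(C)C(=O)C2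
F6 | step 13 | methanesulfonate of F5 | CC1=CC(OC1=O)C(OS(C)(=O)=O)[C@@H](C)[C@H]1CC[C@H](C)[C@@]12CC=C(C)C(=O)C2
F7 | step 12 | (1R,4S,5S)-1-[(2S)-but-3-yn-2-yl]-4,8-dimethylspiro[4.5]dec-8-en-7-one | C#C[C@@H](C)[C@H]1CC[C@H](C)[C@@]12CC=C(C)C(=O)C2
F8 | step 12 | (1Z)-enol ester isomer of 21 | I/C=C(/C)C(=O)O/C=C\[C@@H](C)[C@H]1CC[C@H](C)[C@@]12CC=C(C)C(=O)C2
F9 | step 12 | (5E)-isomer of 22 | CC1=C/C(=C\[C@@H](C)[C@H]2CC[C@H](C)[C@@]23CC=C(C)C(=O)C3)OC1=O
F10 | step 14 | (16S)-alcohol, C16 epimer of 23 | CC1=C/C(=C/[C@@H](C)[C@H]2CC[C@H](C)[C@@]23CC=C(C)[C@@H](O)C3)OC1=O
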